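**Plan**
- Retrosynthesis: the aryl–vinyl bond of the propenal chain is cut first (Heck reaction on an aryl bromide). Then the O1–C2 and C2–C3 bonds of the dioxane ring are cut, which removes the benzylic carbon as an aryl carbene and leaves a five-membered 2-methyl-1,3-benzodioxole. Last, the two acetal C–O bonds are cut.
- Forward: bromo-methoxy-catechol (Dakin oxidation) → 1,3-dioxole ring (acetal) → enlargement by one carbon to the 1,4-dioxane ring (oxonium ylide, [1,2]-shift) → propenal chain.
- Enabling feature: in the O1–C2–C3–O4 unit both sp3 carbons lie between two aryl ether oxygens. C3 with its methyl group can therefore first be the acetal carbon of a benzodioxole and migrate as an oxygen-stabilised centre. The C5 methoxy group beside O4 and the substituent para to O4 tell the two oxygens apart.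
- Stereochemistry: the benzylic centre comes from a chiral copper catalyst at the ylide stage, and the methyl-bearing centre is placed trans by the shift. The acetal is racemic, so the cis isomer from its mismatched enantiomer is removed by chromatography.

Key step: step 4

Assumption: the sense of induction of the copper–bisoxazoline catalyst at the benzylic carbon cannot be taken from a close model. It is to be established on a first run. Compounds 1 and 4 and all reagents are taken as commercial.

**Step 1**
Reactants: 1 5-bromo-2-hydroxy-3-methoxybenzaldehyde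
Product: 2 5-bromo-3-methoxybenzene-1,2-diol
Conditions: 30% aq. H2O2 (1.1 equiv), NaOH (1.0 equiv), H2O, 0 °C → rt, N2; then HCl
Reagents that add atoms: hydrogen peroxide, OO
Why: Dakin oxidation, in which the hydroperoxide anion adds to the aldehyde, the aryl group with its ortho phenoxide migrates to oxygen and the aryl formate is hydrolysed in the flask; no stereocentre is formed.

**Step 2**
Reactants: 2 5-bromo-3-methoxybenzene-1,2-diol
Product: 3 rac-6-bromo-4-methoxy-2-methyl-1,3-benzodioxole
Conditions: CH3CH(OEt)2 (2 equiv), TsOH (5 mol %), toluene, 100 °C, EtOH distilled off, N2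
Reagents that add atoms: acetaldehyde diethyl acetal, CCOC(C)OCC
Why: Acid-catalysed transacetalisation, in which the second hydroxyl closes the 1,3-dioxole ring by 5-exo attack on the oxocarbenium ion and removal of ethanol drives the exchange; the acetal carbon is a stereocentre only because the arene is unsymmetrical, and 3 is racemic.

**Step 3**
Reactants: 4 3,4,5-trimethoxybenzaldehyde
Product: 5 (E)-(3,4,5-trimethoxybenzylidene)hydrazine
Conditions: N2H4·H2O (5 equiv), EtOH, 0 °C → rt, aldehyde added slowly; used fresh
Reagents that add atoms: hydrazine (as the hydrate), NN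
Why: Condensation of an aldehyde with hydrazine to the (E)-hydrazone, with excess hydrazine and inverse addition to suppress azine formation.

**Step 4**
Reactants: 3 rac-6-bromo-4-methoxy-2-methyl-1,3-benzodioxole; 5 (E)-(3,4,5-trimethoxybenzylidene)hydrazine
Product: 7 (2R,3R)-7-bromo-5-methoxy-3-methyl-2-(3,4,5-trimethoxyphenyl)-2,3-dihydro-1,4-benzodioxine, via aryldiazomethane 6 (not isolated)
Conditions: 5, activated MnO2, Na2SO4, CH2Cl2, −10 °C, cold filtration; filtrate added over 4 h to 3 (3 equiv, excess recovered), Cu(MeCN)4PF6 (5 mol %), tBu-box (6 mol %, the enantiomer that delivers 2R in 7), 4 Å MS, CH2Cl2, −20 → 0 °C; chromatography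
Reagents that add atoms: none
Why: Proposed new method: MnO2 dehydrogenates 5 to the aryldiazomethane 6, whose copper carbene is attacked by the in-plane lone pair of dioxole oxygen O1 of 3 (the oxygen next to C7–H) to give a copper-bound oxonium ylide; the acetal carbon C2, stabilised by O3 as an oxocarbenium ion or α-oxy radical, then shifts from O1 to the ylide carbon ([1,2]-Stevens shift), so the carbene carbon is inserted into the O1–C2 bond and the five-membered 1,3-dioxole becomes the six-membered 1,4-dioxane. The closest known reaction type is the copper-catalysed, ligand-controlled ring expansion of oxetanes and of 1,3-dioxolanes by diazo compounds through oxonium ylides; new here are an aryl ether oxygen as the nucleophile and a carbene without an acceptor group. The six-membered ring closes through the new C–C bond between the benzylic ylide carbon and the migrating acetal carbon, a 1,2-shift that is formally a 6-endo attack of the copper-bound carbon on the ring-opened oxocarbenium ion. The benzylic stereocentre (C2 of 7) is set by the bisoxazoline ligand when the prochiral carbene carbon bonds to oxygen, and the methyl-bearing centre (C3 of 7) is expected trans to the aryl group because the shift passes through a half-chair with both groups pseudoequatorial. If the shift keeps the configuration of the acetal carbon, as in the oxetane case, only the matched enantiomer of racemic 3 can give trans-7 and the other gives the cis isomer, which is separated by chromatography. The step needs a choice between the two dioxole oxygens, secured by the C4 methoxy group that shields O3 in the ring plane and by the para bromine that slightly lowers the electron density at O3; it also needs ylide formation to outrun carbene dimerisation, secured by slow addition of 6 to excess 3, and copper is chosen because it favours ylide formation over insertion into the acetal C–H bond.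

**Step 5**
Reactants: 7 (2R,3R)-7-bromo-5-methoxy-3-methyl-2-(3,4,5-trimethoxyphenyl)-2,3-dihydro-1,4-benzodioxine
Product: 9 (2E)-3-[(2R,3R)-5-methoxy-3-methyl-2-(3,4,5-trimethoxyphenyl)-2,3-dihydro-1,4-benzodioxin-7-yl]prop-2-enal (target), via enal diethyl acetal 8 (not isolated)
Conditions: CH2=CHCH(OEt)2 (3 equiv), Pd(OAc)2 (3 mol %), nBu4NOAc (2 equiv), K2CO3 (1.5 equiv), KCl, DMF, 90 °C; then 2 M HCl, rt
Reagents that add atoms: acrolein diethyl acetal, C=CC(OCC)OCC; water, O
Why: Heck reaction of the aryl bromide with the vinyl acetal under phosphine-free conditions with acetate and chloride additives, which give cinnamaldehyde acetals by syn insertion and syn β-hydride elimination away from the acetal carbon (E alkene), followed by mild acetal hydrolysis; the ring stereocentres are remote and untouched.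

**Compound list**
1 | 5-bromo-2-hydroxy-3-methoxybenzaldehyde | COc1cc(Br)cc(C=O)c1O | starting material
2 | 5-bromo-3-methoxybenzene-1,2-diol | COc1cc(Br)cc(O)c1O | intermediate
3 | rac-6-bromo-4-methoxy-2-methyl-1,3-benzodioxole | CC1Oc2cc(Br)cc(OC)c2O1 | intermediate
4 | 3,4,5-trimethoxybenzaldehyde | COc1cc(C=O)cc(OC)c1OC | starting material
5 | (E)-(3,4,5-trimethoxybenzylidene)hydrazine | COc1cc(/C=N/N)cc(OC)c1OC | intermediate
6 | 5-(diazomethyl)-1,2,3-trimethoxybenzene | COc1cc(C=[N+]=[N-])cc(OC)c1OC | intermediate (not isolated)
7 | (2R,3R)-7-bromo-5-methoxy-3-methyl-2-(3,4,5-trimethoxyphenyl)-2,3-dihydro-1,4-benzodioxine | COc1cc([C@H]2Oc3cc(Br)cc(OC)c3O[C@@H]2C)cc(OC)c1OC | intermediate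
8 | (2R,3R)-7-[(1E)-3,3-diethoxyprop-1-en-1-yl]-5-methoxy-3-methyl-2-(3,4,5-trimethoxyphenyl)-2,3-dihydro-1,4-benzodioxine | COc1cc([C@H]2Oc3cc(/C=C/C(OCC)OCC)cc(OC)c3O[C@@H]2C)cc(OC)c1OC | intermediate (not isolated)
9 | (2E)-3-[(2R,3R)-5-methoxy-3-methyl-2-(3,4,5-trimethoxyphenyl)-2,3-dihydro-1,4-benzodioxin-7-yl]prop-2-enal | COc1cc([C@H]2Oc3cc(/C=C/C=O)cc(OC)c3O[C@@H]2C)cc(OC)c1OC | target

**Count**
Total steps: 5. Longest linear sequence: 4 steps (1 → 2 → 3 → 7 → 9); step 3 lies on the short branch.

**Steps most likely to fail**

1. Step 4 (proposed new method). Carbene dimerisation may outrun ylide formation at the weakly basic aryl ether oxygen. The ylide may form at the hindered oxygen. Ligand control at the benzylic carbon may be weak, or retention at the racemic acetal carbon may leave little trans isomer or low enantiomeric purity.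
 Fallback with known chemistry, setting out from 1 and coming back at 7: Mitsunobu reaction of 1 with methyl (S)-lactate (PPh3, DIAD, THF) should give, with inversion, methyl (2R)-2-(4-bromo-2-formyl-6-methoxyphenoxy)propanoate F1. Baeyer–Villiger (Dakin-type) oxidation with mCPBA, hydrolysis of the aryl formate (aq. KHCO3, MeOH) and acid-catalysed lactonisation (TsOH, toluene) should give (3R)-7-bromo-5-methoxy-3-methyl-2,3-dihydro-1,4-benzodioxin-2-one F2. Reduction with iBu2AlH (CH2Cl2, −78 °C) should give the lactol (3R)-7-bromo-5-methoxy-3-methyl-2,3-dihydro-1,4-benzodioxin-2-ol F3. Commercial 3,4,5-trimethoxyphenylmagnesium bromide (THF, −40 → 0 °C) adds to its open form to give (2R)-2-(4-bromo-2-hydroxy-6-methoxyphenoxy)-1-(3,4,5-trimethoxyphenyl)propan-1-ol F4 as both carbinol epimers. Acid (TsOH or BF3·OEt2, CH2Cl2) then closes the ring through the benzylic cation to the thermodynamically preferred trans isomer 7. The methyl-bearing centre comes from the lactate and is not touched.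

2. Step 5. Oxidative addition of the electron-rich aryl bromide may be slow, and β-hydride elimination toward the acetal carbon would divert material to the saturated ester.
 Fallback, setting out from 7 and coming back at 9: bromine–lithium exchange (nBuLi, THF, −78 °C) and quench with DMF should give (2R,3R)-5-methoxy-3-methyl-2-(3,4,5-trimethoxyphenyl)-2,3-dihydro-1,4-benzodioxine-7-carbaldehyde F5. Wittig reaction with Ph3P=CHCHO (toluene, 80 °C) then gives the (E)-enal 9.

3. Step 2. Acetal exchange with the poorly nucleophilic phenolic hydroxyls may be slow, and the electron-rich ring may be C-alkylated by the oxocarbenium ion or the catechol may oxidise in air.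
 Fallback, setting out from 2 and coming back at 3: transfer vinylation with vinyl acetate ([Ir(cod)Cl]2, Na2CO3, toluene, 100 °C) should give the mono vinyl ether 4-bromo-2-(ethenyloxy)-6-methoxyphenol F6. With PPTS (CH2Cl2) the neighbouring hydroxyl adds in the Markovnikov sense to the vinyl ether and closes the dioxole ring to 3.

**Further compounds**
F1 | step 4 | methyl (2R)-2-(4-bromo-2-formyl-6-methoxyphenoxy)propanoate | C[C@@H](Oc1c(C=O)cc(Br)cc1OC)C(=O)OC
F2 | step 4 | (3R)-7-bromo-5-methoxy-3-methyl-2,3-dihydro-1,4-benzodioxin-2-one | C[C@H]1Oc2c(OC)cc(Br)cc2OC1=O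
F3 | step 4 | (3R)-7-bromo-5-methoxy-3-methyl-2,3-dihydro-1,4-benzodioxin-2-ol | C[C@H]1Oc2c(OC)cc(Br)cc2OC1O
F4 | step 4 | (2R)-2-(4-bromo-2-hydroxy-6-methoxyphenoxy)-1-(3,4,5-trimethoxyphenyl)propan-1-ol | C[C@@H](Oc1c(O)cc(Br)cc1OC)C(O)c1cc(OC)c(OC)c(OC)c1
F5 | step 5 | (2R,3R)-5-methoxy-3-methyl-2-(3,4,5-trimethoxyphenyl)-2,3-dihydro-1,4-benzodioxine-7-carbaldehyde | COc1cc([C@H]2Oc3cc(C=O)cc(OC)c3O[C@@H]2C)cc(OC)c1OC
F6 | step 2 | 4-bromo-2-(ethenyloxy)-6-methoxyphenol | C=COc1cc(Br)cc(OC)c1O
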